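**Plan**

- Retrosynthesis: the four β C–Br bonds (C3, C4, C3', C4') are cut first, then the two N–H bonds are traced back to N-sulfonyl groups that leave as sulfinate, then N1–C5 and N1'–C5' are cut, and last the C2–C3/C2'–C3' bonds (allylation of a glyoxal diimine) and the C4=C5/C4'=C5' bonds (dibromomethylenation).
- Enabling feature: in each pyrrole ring the unit N1–C5(Br)=C4 is a C=CBr2 terminus in which nitrogen has taken the place of one bromine, and N1–C2–C2'–N1' is a 1,2-diamine. Both rings can therefore be closed from one open-chain bis(gem-dibromoalkene) bis-sulfonamide with the α-bromines already in place.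
- Forward: the C8 diamine chain is assembled from glyoxal, two equivalents of a sulfinamide and two allyl units (steps 1–3), each terminal CH2 is exchanged for CBr2 (steps 4–6), both five-membered rings close together by double copper-catalysed C–N coupling (step 7), sulfinate loss aromatises them (step 8) and NBS fills the four β positions (step 9).
- Stereochemistry: the target has no stereocentre. The two carbinamine centres set by the sulfinyl auxiliary in step 2 only ensure that a single diastereomer is handled, and they are erased in step 8.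

Key step: step 7

Assumption: the allylzinc addition is taken to follow the usual zinc-bound chair model, which from the appropriate sulfinamide enantiomer leads to the (4R,5R)-diamine. Any other diastereomer or the enantiomer would serve equally well because both centres disappear in step 8. In the two-fold steps the singly reacted species is a transient of the same reaction and carries no number.

**Route**

Step 1
Reactants: 1 glyoxal (40 wt % in water), 2 2-methylpropane-2-sulfinamide (two equivalents; enantiomer chosen for the (4R,5R) product of step 2)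
Product: 3 N,N'-[(1E,2E)-ethane-1,2-diylidene]bis(2-methylpropane-2-sulfinamide)
Conditions: 2 (2.1 equiv), anhydrous CuSO4 (excess), CH2Cl2, rt
Reagents that add atoms: 2-methylpropane-2-sulfinamide 2 (second equivalent), CC(C)(C)S(=O)N
Why: CuSO4-mediated condensation of a sulfinamide with an aldehyde (sulfinimine formation), carried out at both carbonyl groups of glyoxal with two equivalents of 2, which should give the thermodynamic (E,E)-bis-aldimine with the sulfur centres untouched.

Step 2
Reactants: 3 N,N'-[(1E,2E)-ethane-1,2-diylidene]bis(2-methylpropane-2-sulfinamide), 4 allyl bromide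
Product: 5 N,N'-[(4R,5R)-octa-1,7-diene-4,5-diyl]bis(2-methylpropane-2-sulfinamide)
Conditions: Zn dust (activated), allyl bromide (excess), THF, 0 °C → rt; sat. aq. NH4Cl
Reagents that add atoms: allylzinc bromide, C=CC[Zn]Br (formed in the flask from allyl bromide 4, C=CCBr, and Zn)
Why: Barbier-type aza-allylation of N-sulfinyl aldimines, in which, with the chosen hand of the auxiliary, each allyl group should be delivered through a zinc-bound Zimmerman–Traxler-type chair to the Re face of its aldimine carbon, so that both auxiliaries act in the same sense and the C2-symmetric (4R,5R)-diamine is expected.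

Step 3
Reactants: 5 N,N'-[(4R,5R)-octa-1,7-diene-4,5-diyl]bis(2-methylpropane-2-sulfinamide)
Product: 7 N,N'-[(4R,5R)-octa-1,7-diene-4,5-diyl]bis(4-methylbenzenesulfonamide), via diamine dihydrochloride 6 (not isolated)
Conditions: HCl (4 M in dioxane), MeOH, 0 °C → rt, evaporate; then TsCl (2.5 equiv), Et3N, DMAP (cat.), CH2Cl2, 0 °C → rt
Reagents that add atoms: p-toluenesulfonyl chloride, Cc1ccc(cc1)S(Cl)(=O)=O
Why: acidic methanolysis of the N–S bond of a tert-butanesulfinamide followed by standard sulfonylation of the liberated primary amines; neither operation touches C4 or C5.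

Step 4
Reactants: 7 N,N'-[(4R,5R)-octa-1,7-diene-4,5-diyl]bis(4-methylbenzenesulfonamide)
Product: 8 di-tert-butyl [(4R,5R)-octa-1,7-diene-4,5-diyl]bis[(4-methylbenzenesulfonyl)carbamate]
Conditions: Boc2O (3 equiv), DMAP, Et3N, MeCN, rt → 40 °C
Reagents that add atoms: di-tert-butyl dicarbonate, CC(C)(C)OC(=O)OC(=O)OC(C)(C)C
Why: DMAP-catalysed acylation of a sulfonamide N–H; capping both nitrogens should keep each of them from adding to the aldehyde of the neighbouring arm (a five-membered N-sulfonyl hemiaminal) once the alkenes are cleaved.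

Step 5
Reactants: 8 di-tert-butyl [(4R,5R)-octa-1,7-diene-4,5-diyl]bis[(4-methylbenzenesulfonyl)carbamate], 9 carbon tetrabromide
Product: 11 di-tert-butyl [(4R,5R)-1,1,8,8-tetrabromoocta-1,7-diene-4,5-diyl]bis[(4-methylbenzenesulfonyl)carbamate], via dialdehyde 10 (not isolated)
Conditions: O3, CH2Cl2, −78 °C, then PPh3, −78 °C → rt; partial concentration; solution added to pre-mixed CBr4/PPh3 (excess), CH2Cl2, 0 °C
Reagents that add atoms: carbon tetrabromide 9, BrC(Br)(Br)Br (delivered as Ph3P=CBr2); ozone, [O-][O+]=O (supplies only the carbonyl oxygens of 10)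
Why: ozonolysis with reductive work-up followed by Ramirez dibromomethylenation (the first stage of the Corey–Fuchs sequence) under neutral conditions; the β-imido dialdehyde is carried on crude so that base- or silica-induced β-elimination of the imide is avoided.

Step 6
Reactants: 11 di-tert-butyl [(4R,5R)-1,1,8,8-tetrabromoocta-1,7-diene-4,5-diyl]bis[(4-methylbenzenesulfonyl)carbamate]
Product: 12 N,N'-[(4R,5R)-1,1,8,8-tetrabromoocta-1,7-diene-4,5-diyl]bis(4-methylbenzenesulfonamide)
Conditions: TFA/CH2Cl2 (1:4), 0 °C → rt
Reagents that add atoms: none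
Why: acidolysis of the tert-butyl carbamates with loss of isobutene and CO2; the sulfonamides, the two stereocentres and the gem-dibromoalkenes are inert to TFA.

Step 7
Reactants: 12 N,N'-[(4R,5R)-1,1,8,8-tetrabromoocta-1,7-diene-4,5-diyl]bis(4-methylbenzenesulfonamide)
Product: 13 (2R,2'R)-5,5'-dibromo-1,1'-bis(4-methylbenzenesulfonyl)-2,2',3,3'-tetrahydro-1H,1'H-2,2'-bipyrrole
Conditions: CuI (20 mol %), N,N'-dimethylethylenediamine (40 mol %), K3PO4 (4 equiv), degassed toluene (0.01 M), 85 °C, Ar, dark
Reagents that add atoms: none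
Why: Proposed new method: K3PO4 deprotonates each sulfonamide, the amide binds diamine-ligated monovalent copper, and this copper amidate activates the C–Br bond lying cis to the chain (oxidative addition to a six-membered cupracycle of trivalent copper, then C–N reductive elimination), which forms N1–C5 and N1'–C5' and leaves the second bromine of each CBr2 carbon on C5 and C5'. The closest known reaction type is the intramolecular copper- or palladium-catalysed amination of gem-dibromoalkenes that gives 2-bromoindoles and cyclic α-bromoenamides, together with the copper-catalysed intramolecular N-vinylation of sulfonamides; what is new is the two-fold use on a purely aliphatic diamine with two competing arms. Both five-membered rings close in the 5-endo mode (nitrogen onto the terminal sp2 carbon, the C4=C5 bond ending inside the ring), which is acceptable because the bond is made by reductive elimination at copper and not by a Baldwin-type attack on the π bond. No stereocentre is created, and C2 and C2' are untouched and keep their configuration. The step needs own-arm closure to the five-membered ring in preference to six-membered closure onto the neighbouring arm, which the shorter tether and the smaller cupracycle (six against seven atoms) should secure. It also needs mono-substitution at each CBr2 carbon without loss of HBr, which rests on the weak, sparingly soluble base, on the inability of a cyclic bromoenamide to collapse to an ynamide and on the lower reactivity of the electron-rich C5–Br bond of the product, while high dilution suppresses intermolecular coupling.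

Step 8
Reactants: 13 (2R,2'R)-5,5'-dibromo-1,1'-bis(4-methylbenzenesulfonyl)-2,2',3,3'-tetrahydro-1H,1'H-2,2'-bipyrrole
Product: 14 5,5'-dibromo-1H,1'H-2,2'-bipyrrole
Conditions: DBU (6 equiv), DMF, 60 °C, Ar, dark; cold pH 7 buffer/Et2O work-up, crude used at once
Reagents that add atoms: none
Why: base-induced elimination of p-toluenesulfinate from an N-sulfonyl 2,3-dihydropyrrole followed by prototropic shift to the aromatic 1H-pyrrole, a desulfinylative aromatisation known for N-tosyl dihydropyrroles from 5-endo cyclisations; C2 and C2' become sp2 here, so both stereocentres disappear.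

Step 9
Reactants: 14 5,5'-dibromo-1H,1'H-2,2'-bipyrrole
Product: 15 3,3',4,4',5,5'-hexabromo-1H,1'H-2,2'-bipyrrole
Conditions: NBS (4.1 equiv), THF, −78 °C → 0 °C, dark
Reagents that add atoms: N-bromosuccinimide, BrN1C(=O)CCC1=O
Why: electrophilic aromatic bromination of an electron-rich pyrrole; with C2/C2' occupied by the biaryl bond and C5/C5' by bromine, only the four β positions remain, so exhaustive bromination has a single outcome.

**Compound list**

1 | glyoxal | O=CC=O | starting material
2 | 2-methylpropane-2-sulfinamide (one enantiomer; its hand, the same at every sulfur of 2, 3 and 5, is not drawn) | CC(C)(C)S(=O)N | starting material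
3 | N,N'-[(1E,2E)-ethane-1,2-diylidene]bis(2-methylpropane-2-sulfinamide) | CC(C)(C)S(=O)/N=C/C=N/S(=O)C(C)(C)C | intermediate
4 | allyl bromide | C=CCBr | starting material
5 | N,N'-[(4R,5R)-octa-1,7-diene-4,5-diyl]bis(2-methylpropane-2-sulfinamide) | CC(C)(C)S(=O)N[C@H](CC=C)[C@@H](CC=C)NS(=O)C(C)(C)C | intermediate
6 | (4R,5R)-octa-1,7-diene-4,5-diamine dihydrochloride | N[C@H](CC=C)[C@@H](CC=C)N.Cl.Cl | intermediate
7 | N,N'-[(4R,5R)-octa-1,7-diene-4,5-diyl]bis(4-methylbenzenesulfonamide) | Cc1ccc(cc1)S(=O)(=O)N[C@H](CC=C)[C@@H](CC=C)NS(=O)(=O)c1ccc(C)cc1 | intermediate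
8 | di-tert-butyl [(4R,5R)-octa-1,7-diene-4,5-diyl]bis[(4-methylbenzenesulfonyl)carbamate] | Cc1ccc(cc1)S(=O)(=O)N(C(=O)OC(C)(C)C)[C@H](CC=C)[C@@H](CC=C)N(C(=O)OC(C)(C)C)S(=O)(=O)c1ccc(C)cc1 | intermediate
9 | carbon tetrabromide | BrC(Br)(Br)Br | starting material
10 | di-tert-butyl [(3R,4R)-1,6-dioxohexane-3,4-diyl]bis[(4-methylbenzenesulfonyl)carbamate] | Cc1ccc(cc1)S(=O)(=O)N(C(=O)OC(C)(C)C)[C@H](CC=O)[C@@H](CC=O)N(C(=O)OC(C)(C)C)S(=O)(=O)c1ccc(C)cc1 | intermediate
11 | di-tert-butyl [(4R,5R)-1,1,8,8-tetrabromoocta-1,7-diene-4,5-diyl]bis[(4-methylbenzenesulfonyl)carbamate] | Cc1ccc(cc1)S(=O)(=O)N(C(=O)OC(C)(C)C)[C@H](CC=C(Br)Br)[C@@H](CC=C(Br)Br)N(C(=O)OC(C)(C)C)S(=O)(=O)c1ccc(C)cc1 | intermediate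
12 | N,N'-[(4R,5R)-1,1,8,8-tetrabromoocta-1,7-diene-4,5-diyl]bis(4-methylbenzenesulfonamide) | Cc1ccc(cc1)S(=O)(=O)N[C@H](CC=C(Br)Br)[C@@H](CC=C(Br)Br)NS(=O)(=O)c1ccc(C)cc1 | intermediate
13 | (2R,2'R)-5,5'-dibromo-1,1'-bis(4-methylbenzenesulfonyl)-2,2',3,3'-tetrahydro-1H,1'H-2,2'-bipyrrole | Cc1ccc(cc1)S(=O)(=O)N1C(Br)=CC[C@@H]1[C@H]1CC=C(Br)N1S(=O)(=O)c1ccc(C)cc1 | intermediate
14 | 5,5'-dibromo-1H,1'H-2,2'-bipyrrole | Brc1ccc([nH]1)-c1ccc(Br)[nH]1 | intermediate
15 | 3,3',4,4',5,5'-hexabromo-1H,1'H-2,2'-bipyrrole | Brc1[nH]c(-c2[nH]c(Br)c(Br)c2Br)c(Br)c1Br | target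

**Step count and risks**

Total step count: 9. Longest linear sequence: 9 steps (1 → 15).

Steps most likely to fail:

1. Step 7. Loss of HBr from the CBr2 termini to bromoalkynes, followed by intermolecular N-alkynylation and oligomerisation, may compete with ring closure. Six-membered closure onto the neighbouring arm is possible, as is further amination at the retained C5–Br bond by the second sulfonamide, and the bromoenamide may hydrolyse on work-up. The fallback gives up the retained bromine and uses known reactions only. Setting out from 12, palladium-catalysed hydrogenolysis with Bu3SnH (Pd(PPh3)4 cat., toluene, rt), which is known to remove the bromine trans to the alkyl chain, would give N,N'-[(1Z,4R,5R,7Z)-1,8-dibromoocta-1,7-diene-4,5-diyl]bis(4-methylbenzenesulfonamide) F1. The established copper-catalysed intramolecular N-vinylation of sulfonamides with simple (Z)-vinyl bromides (CuI, N,N'-dimethylethylenediamine, Cs2CO3, toluene, 90 °C, high dilution) would then close both rings to (2R,2'R)-1,1'-bis(4-methylbenzenesulfonyl)-2,2',3,3'-tetrahydro-1H,1'H-2,2'-bipyrrole F2. Elimination of sulfinate (tBuOK, DMSO, rt) would give 1H,1'H-2,2'-bipyrrole F3, and exhaustive bromination with NBS (6 equiv, THF, −78 °C → 0 °C) rejoins the route at 15, all six bromines then coming from NBS.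

2. Step 8. Removal of a weakly acidic ring proton may be slow, so elimination may stall at the mono-pyrrole, and the N-unprotected α-bromopyrrole may decompose through acid, light or air during work-up. The fallback aromatises by dehydrogenation and keeps nitrogen protected until all bromines are in place. Setting out from 13, DDQ (toluene, 80 °C) should give 5,5'-dibromo-1,1'-bis(4-methylbenzenesulfonyl)-1H,1'H-2,2'-bipyrrole F4. Bromination of the four β positions (Br2, NaOAc, AcOH, 50 °C) would give 3,3',4,4',5,5'-hexabromo-1,1'-bis(4-methylbenzenesulfonyl)-1H,1'H-2,2'-bipyrrole F5. Mild hydrolysis of the N-sulfonyl groups (NaOH, MeOH/THF/H2O, rt), easy because the polybrominated pyrrolide is a good leaving group, rejoins the route at 15.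

3. Step 5. The β-imido dialdehyde may lose the N-Boc sulfonamide by E1cB elimination to an enal before or during olefination, and residual formaldehyde may consume the ylide. The fallback carries nitrogen through the aldehyde stage as a phthalimide, a much poorer leaving group, and sulfonylates last. Setting out from 6 (isolated as the salt by evaporation), heating with phthalic anhydride and Et3N in toluene with azeotropic removal of water would give 2,2'-[(4R,5R)-octa-1,7-diene-4,5-diyl]bis(isoindoline-1,3-dione) F6. Ozonolysis (O3, CH2Cl2, −78 °C; PPh3) would give 2,2'-[(3R,4R)-1,6-dioxohexane-3,4-diyl]bis(isoindoline-1,3-dione) F7, and CBr4/PPh3 (CH2Cl2, 0 °C) would give 2,2'-[(4R,5R)-1,1,8,8-tetrabromoocta-1,7-diene-4,5-diyl]bis(isoindoline-1,3-dione) F8. Hydrazinolysis (N2H4·H2O, EtOH, 50 °C) would release (4R,5R)-1,1,8,8-tetrabromoocta-1,7-diene-4,5-diamine F9, and TsCl/pyridine (CH2Cl2, 0 °C → rt) rejoins the route at 12.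

Further compounds
F1 | step 7 | N,N'-[(1Z,4R,5R,7Z)-1,8-dibromoocta-1,7-diene-4,5-diyl]bis(4-methylbenzenesulfonamide) | Cc1ccc(cc1)S(=O)(=O)N[C@H](C/C=C\Br)[C@@H](C/C=C\Br)NS(=O)(=O)c1ccc(C)cc1
F2 | step 7 | (2R,2'R)-1,1'-bis(4-methylbenzenesulfonyl)-2,2',3,3'-tetrahydro-1H,1'H-2,2'-bipyrrole | Cc1ccc(cc1)S(=O)(=O)N1C=CC[C@@H]1[C@H]1CC=CN1S(=O)(=O)c1ccc(C)cc1
F3 | step 7 | 1H,1'H-2,2'-bipyrrole | c1cc([nH]c1)-c1ccc[nH]1
F4 | step 8 | 5,5'-dibromo-1,1'-bis(4-methylbenzenesulfonyl)-1H,1'H-2,2'-bipyrrole | Cc1ccc(cc1)S(=O)(=O)n1c(Br)ccc1-c1ccc(Br)n1S(=O)(=O)c1ccc(C)cc1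
F5 | step 8 | 3,3',4,4',5,5'-hexabromo-1,1'-bis(4-methylbenzenesulfonyl)-1H,1'H-2,2'-bipyrrole | Cc1ccc(cc1)S(=O)(=O)n1c(Br)c(Br)c(Br)c1-c1c(Br)c(Br)c(Br)n1S(=O)(=O)c1ccc(C)cc1
F6 | step 5 | 2,2'-[(4R,5R)-octa-1,7-diene-4,5-diyl]bis(isoindoline-1,3-dione) | O=C1c2ccccc2C(=O)N1[C@H](CC=C)[C@@H](CC=C)N1C(=O)c2ccccc2C1=O
F7 | step 5 | 2,2'-[(3R,4R)-1,6-dioxohexane-3,4-diyl]bis(isoindoline-1,3-dione) | O=C1c2ccccc2C(=O)N1[C@H](CC=O)[C@@H](CC=O)N1C(=O)c2ccccc2C1=O
F8 | step 5 | 2,2'-[(4R,5R)-1,1,8,8-tetrabromoocta-1,7-diene-4,5-diyl]bis(isoindoline-1,3-dione) | O=C1c2ccccc2C(=O)N1[C@H](CC=C(Br)Br)[C@@H](CC=C(Br)Br)N1C(=O)c2ccccc2C1=O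
F9 | step 5 | (4R,5R)-1,1,8,8-tetrabromoocta-1,7-diene-4,5-diamine | N[C@H](CC=C(Br)Br)[C@@H](CC=C(Br)Br)N
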